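**Plan**
- Ring A is numbered C1 (CO2Me), C2 (OH), C3 (prenyl), C4 (pyran O), C5 (pyran C), C6 (arylethyl). C2–C5 carry the O/prenyl/O pattern of 2-prenyldimedone, and the adjacent C1/C6 pair carries ester and alkyl like the two sp carbons of an ynoate; this is what lets ring A arise by cycloaddition–cycloreversion.
- Retrosynthesis: cut the aryl O–Si bond; cut the pyran at O–CMe2 and C5–CH (back to a β-resorcylate and 3-methylbut-2-enal); cut ring A at C1–C2 and C5–C6 (back to a bis(silyloxy)cyclohexadiene and an ynoate).
- Forward: diene arm (2 steps from dimedone) and ynoate arm (4 steps from methyl 3-(4-hydroxyphenyl)propanoate); ring A by Diels–Alder/retro-Diels–Alder; then the pyran ring by condensation and oxa-6π closure at the only free ring carbon; then desilylation.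
- Stereochemistry: the target has no stereocentre and no stereogenic double bond (the chromene olefin is held cis by its ring), so nothing has to be set.

Key step: step 7

Remark: dione 3 is drawn as the diketone although it should exist largely as its enol; cycloadduct 12 is racemic and one enantiomer is drawn.

Step 1
Reactants: 1 dimedone; 2 prenyl bromide
Product: 3 5,5-dimethyl-2-(3-methylbut-2-enyl)cyclohexane-1,3-dione
Conditions: KOH (1.0 equiv), H2O, 0 °C → rt; then dilute HCl to pH 3
Reagents that add atoms: none
Why: SN2 C-alkylation of a cyclic 1,3-dione enolate by an allylic bromide is standard, and in water the enolate oxygens are hydrogen-bonded so that C2 should be the preferred nucleophilic site.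

Step 2
Reactants: 3 5,5-dimethyl-2-(3-methylbut-2-enyl)cyclohexane-1,3-dione
Product: 5 5,5-dimethyl-2-(3-methylbut-2-enyl)-1,3-bis(trimethylsilyloxy)cyclohexa-1,3-diene, via silyloxy enone 4 (not isolated)
Conditions: LiN(iPr)2 (1.05 equiv), THF, −78 °C, then Me3SiCl, → 0 °C; LiN(iPr)2 (1.15 equiv), −78 °C, then Me3SiCl, → rt; pentane, filtration under Ar, bulb-to-bulb distillation
Reagents that add atoms: trimethylsilyl chloride, C[Si](C)(C)Cl
Why: O-silylation of the dione enolate gives vinylogous silyl ester 4, and kinetic deprotonation of 4 at the CH2 next to the carbonyl followed by a second O-silylation is the standard silyl enol ether route to 1,3-bis(silyloxy)cyclohexa-1,3-dienes, the prenyl olefin being inert.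

Step 3
Reactants: 6 methyl 3-(4-hydroxyphenyl)propanoate
Product: 7 methyl 3-[4-(tert-butyldimethylsilyloxy)phenyl]propanoate
Conditions: t-BuMe2SiCl, imidazole, DMF, rt
Reagents that add atoms: tert-butyldimethylsilyl chloride, CC(C)(C)[Si](C)(C)Cl
Why: Imidazole-promoted silylation of a phenol is routine and masks the acidic OH, which would otherwise protonate the silyl dienol ether in the cycloaddition.

Step 4
Reactants: 7 methyl 3-[4-(tert-butyldimethylsilyloxy)phenyl]propanoate
Product: 8 3-[4-(tert-butyldimethylsilyloxy)phenyl]propanal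
Conditions: i-Bu2AlH (1.05 equiv), CH2Cl2, −78 °C; MeOH, then aq. KNaC4H4O6
Reagents that add atoms: none
Why: Partial reduction of a methyl 3-arylpropanoate to the aldehyde with one equivalent of i-Bu2AlH at −78 °C is a standard ester-to-aldehyde reduction, and the low temperature should hold back over-reduction.

Step 5
Reactants: 8 3-[4-(tert-butyldimethylsilyloxy)phenyl]propanal
Product: 9 tert-butyl[4-(4,4-dibromobut-3-enyl)phenoxy]dimethylsilane
Conditions: CBr4 (2 equiv), PPh3 (4 equiv), CH2Cl2, 0 °C
Reagents that add atoms: tetrabromomethane, BrC(Br)(Br)Br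
Why: The first stage of the Corey–Fuchs sequence, a Wittig-type dibromo-olefination by Ph3P=CBr2, is reliable for unhindered aliphatic aldehydes and leaves the aryl silyl ether alone.

Step 6
Reactants: 9 tert-butyl[4-(4,4-dibromobut-3-enyl)phenoxy]dimethylsilane
Product: 11 methyl 5-[4-(tert-butyldimethylsilyloxy)phenyl]pent-2-ynoate, via lithium acetylide 10 (not isolated)
Conditions: n-BuLi (2.1 equiv), THF, −78 °C; then ClCO2Me (1.5 equiv), −78 → 0 °C
Reagents that add atoms: methyl chloroformate, COC(=O)Cl
Why: The second stage of the Corey–Fuchs sequence (Br/Li exchange, Fritsch–Buttenberg–Wiechell rearrangement and deprotonation) gives acetylide 10, whose in-flask acylation with a chloroformate is the usual way to a 2-ynoate.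

Step 7
Reactants: 5 5,5-dimethyl-2-(3-methylbut-2-enyl)-1,3-bis(trimethylsilyloxy)cyclohexa-1,3-diene; 11 methyl 5-[4-(tert-butyldimethylsilyloxy)phenyl]pent-2-ynoate
Product: 14 methyl 6-{2-[4-(tert-butyldimethylsilyloxy)phenyl]ethyl}-2,4-dihydroxy-3-(3-methylbut-2-enyl)benzoate, via bicyclo[2.2.2]octadiene cycloadduct 12 (not isolated), via tris(silyl) benzoate 13 (not isolated)
Conditions: 5 (2 equiv), neat, sealed tube, Ar, 175 °C; then THF, 1 M aq. HCl, 0 °C
Reagents that add atoms: none
Why: Electron-rich diene 5 and ynoate 11 should combine in a concerted, asynchronous normal-demand [4+2] cycloaddition in which the unsubstituted, most nucleophilic diene terminus (diene C4, the CH) bonds to the ynoate β-carbon and the silyloxy-bearing terminus (diene C1) bonds to the α-carbon, giving bicyclo[2.2.2]octadiene 12. At the same temperature 12 should undergo retro-[4+2] cycloreversion, expelling its CMe2–CH2 bridge as 2-methylpropene to leave ring A as bis(trimethylsilyl) ether 13, which dilute acid unmasks to 14 while the more robust aryl tert-butyldimethylsilyl ether stays on. The closest known reaction type is the Alder–Rickert synthesis of β-resorcylates from dimedone-derived 1,3-bis(silyloxy)cyclohexa-1,3-dienes and alkyl-substituted acetylenic esters. Ring A is closed by a bimolecular [4+2] annulation that forms C1–C2 and C5–C6 (ring A numbering) in one step and is then aromatised by the cycloreversion, so no endo or exo cyclisation mode applies. No stereocentre is created in the product, since the two bridgehead centres of racemic 12 are erased on aromatisation. The step needs regioselectivity, secured by the 1,3-dioxygen polarisation of the diene that places the ester ortho to C2–O and para to C4–O, and chemoselectivity, secured because the unactivated prenyl olefin is a poor ene partner for an ynoate without Lewis acid and because the gem-dimethyl group makes the thermal 1,5-hydrogen shift of 5 degenerate.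

Step 8
Reactants: 14 methyl 6-{2-[4-(tert-butyldimethylsilyloxy)phenyl]ethyl}-2,4-dihydroxy-3-(3-methylbut-2-enyl)benzoate; 15 3-methylbut-2-enal
Product: 17 methyl 5-{2-[4-(tert-butyldimethylsilyloxy)phenyl]ethyl}-7-hydroxy-2,2-dimethyl-8-(3-methylbut-2-enyl)-2H-chromene-6-carboxylate, via ortho-quinone methide 16 (not isolated)
Conditions: 15 (3 equiv), ethylenediammonium diacetate (20 mol%), toluene, reflux
Reagents that add atoms: none
Why: Amine-salt-catalysed Knoevenagel-type condensation of the enal at C5, the only unsubstituted ring carbon and ortho to the free C4 hydroxyl, should give vinyl ortho-quinone methide 16, which closes by oxa-6π electrocyclisation to the 2,2-dimethyl-2H-chromene (the known chromenylation of resorcinols with enals), while the ester-chelated C2 hydroxyl has no free ortho carbon.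

Step 9
Reactants: 17 methyl 5-{2-[4-(tert-butyldimethylsilyloxy)phenyl]ethyl}-7-hydroxy-2,2-dimethyl-8-(3-methylbut-2-enyl)-2H-chromene-6-carboxylate
Product: 18 methyl 7-hydroxy-5-[2-(4-hydroxyphenyl)ethyl]-2,2-dimethyl-8-(3-methylbut-2-enyl)-2H-chromene-6-carboxylate (CNP0133674.0)
Conditions: Bu4NF (1.1 equiv), AcOH (1.1 equiv), THF, 0 °C
Reagents that add atoms: none
Why: Fluoride cleavage of an aryl silyl ether is fast at 0 °C and, buffered with acetic acid, should leave the methyl ester, the chromene and the prenyl group untouched.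

**Compound list**
1 | dimedone (5,5-dimethylcyclohexane-1,3-dione) | CC1(C)CC(=O)CC(=O)C1 | starting material
2 | prenyl bromide (1-bromo-3-methylbut-2-ene) | CC(C)=CCBr | starting material
3 | 5,5-dimethyl-2-(3-methylbut-2-enyl)cyclohexane-1,3-dione | CC(C)=CCC1C(=O)CC(C)(C)CC1=O | intermediate
4 | 5,5-dimethyl-2-(3-methylbut-2-enyl)-3-(trimethylsilyloxy)cyclohex-2-en-1-one | CC(C)=CCC1=C(O[Si](C)(C)C)CC(C)(C)CC1=O | intermediate
5 | 5,5-dimethyl-2-(3-methylbut-2-enyl)-1,3-bis(trimethylsilyloxy)cyclohexa-1,3-diene | C[Si](C)(C)OC1=CC(C)(C)CC(O[Si](C)(C)C)=C1CC=C(C)C | intermediate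
6 | methyl 3-(4-hydroxyphenyl)propanoate | COC(=O)CCc1ccc(O)cc1 | starting material
7 | methyl 3-[4-(tert-butyldimethylsilyloxy)phenyl]propanoate | COC(=O)CCc1ccc(O[Si](C)(C)C(C)(C)C)cc1 | intermediate
8 | 3-[4-(tert-butyldimethylsilyloxy)phenyl]propanal | O=CCCc1ccc(O[Si](C)(C)C(C)(C)C)cc1 | intermediate
9 | tert-butyl[4-(4,4-dibromobut-3-enyl)phenoxy]dimethylsilane | BrC(Br)=CCCc1ccc(O[Si](C)(C)C(C)(C)C)cc1 | intermediate
10 | lithium 4-[4-(tert-butyldimethylsilyloxy)phenyl]but-1-yn-1-ide | [Li]C#CCCc1ccc(O[Si](C)(C)C(C)(C)C)cc1 | intermediate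
11 | methyl 5-[4-(tert-butyldimethylsilyloxy)phenyl]pent-2-ynoate | COC(=O)C#CCCc1ccc(O[Si](C)(C)C(C)(C)C)cc1 | intermediate
12 | methyl 3-{2-[4-(tert-butyldimethylsilyloxy)phenyl]ethyl}-8,8-dimethyl-6-(3-methylbut-2-enyl)-1,5-bis(trimethylsilyloxy)bicyclo[2.2.2]octa-2,5-diene-2-carboxylate (racemic, one enantiomer drawn) | COC(=O)C1=C(CCc2ccc(O[Si](C)(C)C(C)(C)C)cc2)[C@@H]2C(O[Si](C)(C)C)=C(CC=C(C)C)[C@@]1(O[Si](C)(C)C)CC2(C)C | intermediate
13 | methyl 6-{2-[4-(tert-butyldimethylsilyloxy)phenyl]ethyl}-3-(3-methylbut-2-enyl)-2,4-bis(trimethylsilyloxy)benzoate | COC(=O)c1c(O[Si](C)(C)C)c(CC=C(C)C)c(O[Si](C)(C)C)cc1CCc1ccc(O[Si](C)(C)C(C)(C)C)cc1 | intermediate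
14 | methyl 6-{2-[4-(tert-butyldimethylsilyloxy)phenyl]ethyl}-2,4-dihydroxy-3-(3-methylbut-2-enyl)benzoate | COC(=O)c1c(O)c(CC=C(C)C)c(O)cc1CCc1ccc(O[Si](C)(C)C(C)(C)C)cc1 | intermediate
15 | 3-methylbut-2-enal | CC(C)=CC=O | starting material
16 | methyl (3Z)-2-{2-[4-(tert-butyldimethylsilyloxy)phenyl]ethyl}-6-hydroxy-5-(3-methylbut-2-enyl)-3-(3-methylbut-2-enylidene)-4-oxocyclohexa-1,5-diene-1-carboxylate (the isomer that can cyclise) | COC(=O)C1=C(CCc2ccc(O[Si](C)(C)C(C)(C)C)cc2)/C(=C/C=C(C)C)C(=O)C(CC=C(C)C)=C1O | intermediate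
17 | methyl 5-{2-[4-(tert-butyldimethylsilyloxy)phenyl]ethyl}-7-hydroxy-2,2-dimethyl-8-(3-methylbut-2-enyl)-2H-chromene-6-carboxylate | COC(=O)c1c(O)c(CC=C(C)C)c2c(c1CCc1ccc(O[Si](C)(C)C(C)(C)C)cc1)C=CC(C)(C)O2 | intermediate
18 | methyl 7-hydroxy-5-[2-(4-hydroxyphenyl)ethyl]-2,2-dimethyl-8-(3-methylbut-2-enyl)-2H-chromene-6-carboxylate | COC(=O)c1c(O)c(CC=C(C)C)c2c(c1CCc1ccc(O)cc1)C=CC(C)(C)O2 | target

**Step count**
Total: 9 steps. Longest linear sequence: 7 steps (6 → 18 through steps 3–9); the diene arm (steps 1–2) joins at step 7.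

**Steps most likely to fail**

Step 7. The cycloaddition may stall because a C2-substituted diene and a β-alkyl ynoate are both sluggish partners, and long heating invites protodesilylation of the diene and slow ene-type consumption of the prenyl olefin. The fallback moves the prenyl group out of the cycloaddition; it sets out from 1 and 11 and comes back at 14. Dimedone 1 would be silylated twice as in step 2, through 5,5-dimethyl-3-(trimethylsilyloxy)cyclohex-2-en-1-one F1 in the flask, to 5,5-dimethyl-1,3-bis(trimethylsilyloxy)cyclohexa-1,3-diene F2. Heating F2 with 11 (neat, 160–170 °C) should give methyl 3-{2-[4-(tert-butyldimethylsilyloxy)phenyl]ethyl}-8,8-dimethyl-1,5-bis(trimethylsilyloxy)bicyclo[2.2.2]octa-2,5-diene-2-carboxylate F3, which loses 2-methylpropene to give methyl 6-{2-[4-(tert-butyldimethylsilyloxy)phenyl]ethyl}-2,4-bis(trimethylsilyloxy)benzoate F4. Dilute HCl in THF should then free methyl 6-{2-[4-(tert-butyldimethylsilyloxy)phenyl]ethyl}-2,4-dihydroxybenzoate F5. C-Prenylation of F5 with prenyl bromide 2 and DBU in THF is expected at C3, the carbon between the two hydroxyls and the usual site for 2,4-dihydroxyaryl carbonyl compounds. The C5 and O-alkylated isomers would have to be removed by chromatography, and the route resumes at 14.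

Step 8. Condensation at C5 may be slow because this carbon sits between the hydroxyl and the arylethyl chain on a ring deactivated by the para ester, so that self-condensation of the enal could outrun chromene formation. The fallback builds the pyran from an aryl propargyl ether; it sets out from 14 and comes back at 17. The non-chelated C4 hydroxyl of 14 would be alkylated with 3-chloro-3-methylbut-1-yne (DBU, catalytic CuCl2, MeCN, 0 °C) to give methyl 6-{2-[4-(tert-butyldimethylsilyloxy)phenyl]ethyl}-2-hydroxy-3-(3-methylbut-2-enyl)-4-(2-methylbut-3-yn-2-yloxy)benzoate F6. Heating F6 in N,N-diethylaniline at about 160 °C should trigger the aryl propargyl ether Claisen rearrangement toward the open C5 position, converge on ortho-quinone methide 16 and close to 17.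

Step 1. The alkylation may divert to the enol oxygen or run twice at C2. The fallback replaces the SN2 alkylation by a Tsuji–Trost allylation; it sets out from 1 and comes back at 3. Dimedone 1 would be treated with 3-methylbut-2-enyl acetate and catalytic Pd(PPh3)4 (a zerovalent palladium complex) with Et3N in THF. The soft dione nucleophile should attack the less hindered terminus of the prenyl-palladium intermediate, and any O-allylated material re-ionises under the catalyst and funnels to the C-alkylated dione 3. This fallback makes no compound outside the compound list (F0).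

**Further compounds**
F1 | step 7 | 5,5-dimethyl-3-(trimethylsilyloxy)cyclohex-2-en-1-one | CC1(C)CC(=O)C=C(O[Si](C)(C)C)C1
F2 | step 7 | 5,5-dimethyl-1,3-bis(trimethylsilyloxy)cyclohexa-1,3-diene | C[Si](C)(C)OC1=CC(C)(C)CC(O[Si](C)(C)C)=C1
F3 | step 7 | methyl 3-{2-[4-(tert-butyldimethylsilyloxy)phenyl]ethyl}-8,8-dimethyl-1,5-bis(trimethylsilyloxy)bicyclo[2.2.2]octa-2,5-diene-2-carboxylate (racemic, one enantiomer drawn) | COC(=O)C1=C(CCc2ccc(O[Si](C)(C)C(C)(C)C)cc2)[C@@H]2C(O[Si](C)(C)C)=C[C@@]1(O[Si](C)(C)C)CC2(C)C
F4 | step 7 | methyl 6-{2-[4-(tert-butyldimethylsilyloxy)phenyl]ethyl}-2,4-bis(trimethylsilyloxy)benzoate | COC(=O)c1c(O[Si](C)(C)C)cc(O[Si](C)(C)C)cc1CCc1ccc(O[Si](C)(C)C(C)(C)C)cc1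
F5 | step 7 | methyl 6-{2-[4-(tert-butyldimethylsilyloxy)phenyl]ethyl}-2,4-dihydroxybenzoate | COC(=O)c1c(O)cc(O)cc1CCc1ccc(O[Si](C)(C)C(C)(C)C)cc1
F6 | step 8 | methyl 6-{2-[4-(tert-butyldimethylsilyloxy)phenyl]ethyl}-2-hydroxy-3-(3-methylbut-2-enyl)-4-(2-methylbut-3-yn-2-yloxy)benzoate | COC(=O)c1c(O)c(CC=C(C)C)c(OC(C)(C)C#C)cc1CCc1ccc(O[Si](C)(C)C(C)(C)C)cc1
F0 | step 1 | none | none
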